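**Retrosynthetic overview**
- Feature: in the central coumarin (unit B), the benzene ring C4a-C5-C6-C7-C8-C8a carries oxygen on C7 (OH) and on C8a (ring O1). C8 lies between these two carbons and is bonded to C8 of the terminal coumarin (unit C). This ring is therefore the dehydrogenated form of a 2-arylcyclohexane-1,3-dione.
- Late disconnections: both phenols come from methyl ethers (BBr3). The pyranone of unit B, with its C3-O-aryl bond, comes from a Perkin condensation of a 3-aryl-4-methoxysalicylaldehyde with the 7-O-carboxymethyl ether of umbelliferone (unit A).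
- The salicylaldehyde comes from the dione in three operations: O-methylation to the vinylogous ester, kinetic formylation next to the ketone, and DDQ dehydrogenation.
- The dione comes from a (Z)-6-arylidene delta-enol lactone by methoxide-induced acyl transfer from oxygen to the benzylic carbon. The enol lactone comes from 8-iodo-7-methoxycoumarin and hex-5-ynoic acid by Sonogashira coupling and 6-exo-dig cycloisomerisation.
- Ring order: units A and C are bought as umbelliferone. Then come the temporary delta-lactone, the carbocycle of unit B, its aromatisation, and the pyranone of unit B.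

Key step: step 5

Assumption: the target SMILES gives no axial descriptor for the tetra-ortho-substituted C8(unit B)-C8(unit C) bond. The axis is therefore built without control and the product is taken as the racemate; the target has no stereocentre.

**Step 1**
Reactants: 1 umbelliferone (7-hydroxychromen-2-one)
Product: 2 7-hydroxy-8-iodochromen-2-one
Conditions: I2, KI, aq NH4OH, 0 °C to rt; then dilute H2SO4
Reagents that add atoms: iodine, [I][I]
Why: Electrophilic aromatic iodination of the phenoxide should go to C8, the ortho carbon between C7-O and C8a-O and the most nucleophilic site of 7-hydroxycoumarins, as is established for this reagent mixture.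

**Step 2**
Reactants: 2 7-hydroxy-8-iodochromen-2-one
Product: 3 8-iodo-7-methoxychromen-2-one
Conditions: MeI, K2CO3, acetone, reflux
Reagents that add atoms: iodomethane, CI
Why: Williamson ether synthesis on the acidic phenol leaves the lactone closed, and the methyl ether prevents benzofuran formation from the ortho alkyne in steps 3 and 4.

**Step 3**
Reactants: 3 8-iodo-7-methoxychromen-2-one; 4 hex-5-ynoic acid
Product: 5 6-(7-methoxy-2-oxochromen-8-yl)hex-5-ynoic acid
Conditions: PdCl2(PPh3)2 (cat.), CuI (cat.), Et3N, DMF, 55 °C; then dilute HCl
Reagents that add atoms: none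
Why: In this Sonogashira coupling, zerovalent palladium inserts into the aryl C-I bond despite the two ortho oxygens, the linear copper acetylide makes little steric demand, and the acid travels as its triethylammonium salt.

**Step 4**
Reactants: 5 6-(7-methoxy-2-oxochromen-8-yl)hex-5-ynoic acid
Product: 6 (Z)-6-[(7-methoxy-2-oxochromen-8-yl)methylidene]oxan-2-one
Conditions: AuCl (cat.), K2CO3 (cat.), MeCN, rt to 50 °C
Reagents that add atoms: none
Why: In this metal-catalysed cycloisomerisation of an alkynoic acid, the carboxylate attacks the AuCl-activated alkyne anti in a 6-exo-dig closure, and protodeauration with retention places aryl and ring oxygen cis, which is the Z alkene.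

**Step 5**
Reactants: 6 (Z)-6-[(7-methoxy-2-oxochromen-8-yl)methylidene]oxan-2-one
Product: 9 2-(7-methoxy-2-oxochromen-8-yl)cyclohexane-1,3-dione, via keto ester 7 (not isolated), via sodium dione enolate 8 (not isolated)
Conditions: NaOMe (3 equiv), MeOH/THF, 0 °C to 40 °C; then 2 M HCl, rt
Reagents that add atoms: none
Why: Methoxide adds to the lactone carbonyl of 6 and expels the enolate oxygen, which gives keto ester 7 and erases the alkene geometry; in 7 the CH2 between the ketone and the aryl ring (future C8 of unit B) is the most acidic carbon. Its enolate attacks the methyl ester carbonyl, the former lactone carbon, and loss of methoxide closes the carbocycle of unit B in a 6-(enolexo)-exo-trig Dieckmann-type acylation. The closest known reaction type is the alkoxide-induced rearrangement of benzylidenephthalides to 2-arylindane-1,3-diones and of arylidene gamma- and delta-enol lactones to 2-aryl cyclic 1,3-diones. No stereocentre is created, because C2 of the product is part of a planar enolate and later of an arene. The step needs C-acylation to win over O-acylation (return to 6) and over plain methanolysis (stop at 7): all these events are reversible under methoxide, only the C-acylated product is withdrawn as the strongly stabilised enolate 8, and every other enolate-carbonyl pairing in 7 would close a four-membered ring. The lactone of unit C can at most be opened reversibly to a Z-cinnamate, which the moderate temperature keeps Z and the HCl work-up closes again.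

**Step 6**
Reactants: 9 2-(7-methoxy-2-oxochromen-8-yl)cyclohexane-1,3-dione
Product: 10 3-methoxy-2-(7-methoxy-2-oxochromen-8-yl)cyclohex-2-en-1-one
Conditions: Me2SO4, K2CO3, acetone, reflux
Reagents that add atoms: dimethyl sulfate, COS(=O)(=O)OC
Why: O-Alkylation of the ambident dione enolate with a hard electrophile should give the vinylogous ester, since C-methylation is blocked by the di-ortho-substituted aryl group on C2 and the symmetry of 9 allows only one product.

**Step 7**
Reactants: 10 3-methoxy-2-(7-methoxy-2-oxochromen-8-yl)cyclohex-2-en-1-one
Product: 12 (6Z)-6-(hydroxymethylidene)-3-methoxy-2-(7-methoxy-2-oxochromen-8-yl)cyclohex-2-en-1-one (chelated enol of the 6-carbaldehyde), via lithium enolate 11 (not isolated)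
Conditions: LDA (commercial solution, 1.1 equiv), THF, -78 °C; HCO2CH2CF3, -78 °C to -30 °C; then AcOH
Reagents that add atoms: 2,2,2-trifluoroethyl formate, O=COCC(F)(F)F
Why: Stork-Danheiser-type kinetic deprotonation of a 3-alkoxyenone occurs only at the alpha-prime CH2 (C6), and the cross-conjugated enolate 11 should undergo Claisen-type C-formylation with the very reactive formate faster than it adds to the electron-rich pyranone of unit C, the product resting as its hydrogen-bonded Z enol so that no stereocentre persists.

**Step 8**
Reactants: 12 (6Z)-6-(hydroxymethylidene)-3-methoxy-2-(7-methoxy-2-oxochromen-8-yl)cyclohex-2-en-1-one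
Product: 14 2-hydroxy-4-methoxy-3-(7-methoxy-2-oxochromen-8-yl)benzaldehyde, via formyl dienone 13 (not isolated)
Conditions: DDQ (1.1 equiv), 1,4-dioxane, rt
Reagents that add atoms: none
Why: DDQ dehydrogenation of an alpha-hydroxymethylene ketone (hydride abstraction from C5 of the enol) installs the C5-C6 double bond, and dienone 13, which still has one ring CH2, should tautomerise at once to the aromatic salicylaldehyde.

**Step 9**
Reactants: 1 umbelliferone; 15 tert-butyl bromoacetate
Product: 16 tert-butyl 2-[(2-oxochromen-7-yl)oxy]acetate
Conditions: K2CO3, acetone, reflux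
Reagents that add atoms: none
Why: This is a Williamson ether synthesis with a reactive alpha-bromo ester, and the tert-butyl ester is chosen so that the acid can be released later without base and so without touching the lactone.

**Step 10**
Reactants: 16 tert-butyl 2-[(2-oxochromen-7-yl)oxy]acetate
Product: 17 2-[(2-oxochromen-7-yl)oxy]acetic acid
Conditions: TFA, CH2Cl2, rt
Reagents that add atoms: none
Why: Acidolysis of the tert-butyl ester proceeds by loss of the tert-butyl cation as isobutene, and the coumarin and the aryl alkyl ether are inert to TFA.

**Step 11**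
Reactants: 14 2-hydroxy-4-methoxy-3-(7-methoxy-2-oxochromen-8-yl)benzaldehyde; 17 2-[(2-oxochromen-7-yl)oxy]acetic acid
Product: 20 7-methoxy-8-(7-methoxy-2-oxochromen-8-yl)-3-[(2-oxochromen-7-yl)oxy]chromen-2-one, via mixed anhydride 18 (not isolated), via aryl ester 19 (not isolated)
Conditions: Ac2O, Et3N, 110 °C
Reagents that add atoms: none
Why: In this Perkin-Oglialoro coumarin synthesis, mixed anhydride 18 acylates the phenol, and the OCH2 group of ester 19, acidified by the carbonyl and the aryloxy group, condenses with the ortho aldehyde with loss of water, a known route from salicylaldehydes and aryloxyacetic acids to 3-aryloxycoumarins.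

**Step 12**
Reactants: 20 7-methoxy-8-(7-methoxy-2-oxochromen-8-yl)-3-[(2-oxochromen-7-yl)oxy]chromen-2-one
Product: 21 triumbelletin, 7-hydroxy-8-(7-hydroxy-2-oxochromen-8-yl)-3-[(2-oxochromen-7-yl)oxy]chromen-2-one
Conditions: BBr3 (10 equiv), CH2Cl2, -78 °C to rt; then H2O
Reagents that add atoms: none
Why: In this Lewis acid-mediated cleavage of aryl methyl ethers, bromide can attack only the two sp3 methyl carbons, so the sp2-O-sp2 ether at C3 of unit B and the three lactones should survive.

**Compound list**
1 | umbelliferone (7-hydroxychromen-2-one) | O=c1ccc2ccc(O)cc2o1 | starting material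
2 | 7-hydroxy-8-iodochromen-2-one | O=c1ccc2ccc(O)c(I)c2o1 | intermediate
3 | 8-iodo-7-methoxychromen-2-one | COc1ccc2ccc(=O)oc2c1I | intermediate
4 | hex-5-ynoic acid | C#CCCCC(=O)O | starting material
5 | 6-(7-methoxy-2-oxochromen-8-yl)hex-5-ynoic acid | COc1ccc2ccc(=O)oc2c1C#CCCCC(=O)O | intermediate
6 | (Z)-6-[(7-methoxy-2-oxochromen-8-yl)methylidene]oxan-2-one | O=C1CCC/C(=C/c2c(OC)ccc3ccc(=O)oc23)O1 | intermediate
7 | methyl 6-(7-methoxy-2-oxochromen-8-yl)-5-oxohexanoate (not isolated) | COC(=O)CCCC(=O)Cc1c(OC)ccc2ccc(=O)oc12 | intermediate
8 | sodium 2-(7-methoxy-2-oxochromen-8-yl)-3-oxocyclohex-1-en-1-olate (not isolated) | [Na+].[O-]C1=C(c2c(OC)ccc3ccc(=O)oc23)C(=O)CCC1 | intermediate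
9 | 2-(7-methoxy-2-oxochromen-8-yl)cyclohexane-1,3-dione (drawn as the diketo tautomer) | O=C1CCCC(=O)C1c1c(OC)ccc2ccc(=O)oc12 | intermediate
10 | 3-methoxy-2-(7-methoxy-2-oxochromen-8-yl)cyclohex-2-en-1-one | COC1=C(c2c(OC)ccc3ccc(=O)oc23)C(=O)CCC1 | intermediate
11 | lithium 5-methoxy-6-(7-methoxy-2-oxochromen-8-yl)cyclohexa-1,5-dien-1-olate (not isolated) | [Li+].[O-]C1=CCCC(OC)=C1c1c(OC)ccc2ccc(=O)oc12 | intermediate
12 | (6Z)-6-(hydroxymethylidene)-3-methoxy-2-(7-methoxy-2-oxochromen-8-yl)cyclohex-2-en-1-one | O/C=C1/CCC(OC)=C(c2c(OC)ccc3ccc(=O)oc23)C1=O | intermediate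
13 | 4-methoxy-5-(7-methoxy-2-oxochromen-8-yl)-6-oxocyclohexa-1,4-diene-1-carbaldehyde (not isolated) | O=CC1=CCC(OC)=C(c2c(OC)ccc3ccc(=O)oc23)C1=O | intermediate
14 | 2-hydroxy-4-methoxy-3-(7-methoxy-2-oxochromen-8-yl)benzaldehyde | O=Cc1ccc(OC)c(-c2c(OC)ccc3ccc(=O)oc23)c1O | intermediate
15 | tert-butyl bromoacetate | CC(C)(C)OC(=O)CBr | starting material
16 | tert-butyl 2-[(2-oxochromen-7-yl)oxy]acetate | CC(C)(C)OC(=O)COc1ccc2ccc(=O)oc2c1 | intermediate
17 | 2-[(2-oxochromen-7-yl)oxy]acetic acid | O=C(O)COc1ccc2ccc(=O)oc2c1 | intermediate
18 | acetic 2-[(2-oxochromen-7-yl)oxy]acetic anhydride (not isolated) | CC(=O)OC(=O)COc1ccc2ccc(=O)oc2c1 | intermediate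
19 | 6-formyl-3-methoxy-2-(7-methoxy-2-oxochromen-8-yl)phenyl 2-[(2-oxochromen-7-yl)oxy]acetate (not isolated) | O=Cc1ccc(OC)c(-c2c(OC)ccc3ccc(=O)oc23)c1OC(=O)COc1ccc2ccc(=O)oc2c1 | intermediate
20 | 7-methoxy-8-(7-methoxy-2-oxochromen-8-yl)-3-[(2-oxochromen-7-yl)oxy]chromen-2-one | COc1ccc2cc(Oc3ccc4ccc(=O)oc4c3)c(=O)oc2c1-c1c(OC)ccc2ccc(=O)oc12 | intermediate
21 | triumbelletin | O=c1ccc2ccc(Oc3cc4ccc(O)c(-c5c(O)ccc6ccc(=O)oc56)c4oc3=O)cc2o1 | target

**Step count**
Total step count: 12.
Longest linear sequence: 10 (steps 1 to 8, 11 and 12). Steps 9 and 10 form the side branch.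

**Steps most likely to fail**

Step 5.
- Risk: methoxide may attack the lactone of unit C, followed by Z-to-E isomerisation of the opened cinnamate or by cyclodehydration of the freed phenoxide onto the neighbouring ketone. Ring closure may also be slow at a carbon that bears a di-ortho-substituted aryl group.
- Fallback: the aryl-C2 bond of the dione is made directly by palladium-catalysed alpha-arylation of a cyclic 1,3-dione, without any alkoxide. It sets out from 3, which is heated with commercial cyclohexane-1,3-dione, Pd(OAc)2, XPhos and K3PO4 in 1,4-dioxane at 100 °C and then acidified. It comes back to the route at 9. No compound outside the list is made (F0).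

Step 7.
- Risk: the amide base or the enolate may add to the pyranone of unit C, gamma-deprotonation may compete, or formylation may occur on oxygen.
- Fallback: the order is reversed, with aromatisation first and formylation of the phenol afterwards. It sets out from 10, which is dehydrogenated with Pd(O2CCF3)2, 2-(dimethylamino)pyridine and TsOH under O2 in DMSO at 80 °C to 8-(2-hydroxy-6-methoxyphenyl)-7-methoxychromen-2-one F1. Magnesium-mediated ortho-formylation (MgCl2, Et3N, paraformaldehyde, MeCN, reflux; Casnati-Skattebol reaction) can then reach only the single free position ortho to the phenol. The fallback comes back to the route at 14, and steps 7 and 8 are left out.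

Step 4.
- Risk: attack of the carboxylate on the hindered, electron-rich internal alkyne may be slow, closure may drift towards 7-endo-dig, and the enol lactone may hydrolyse during isolation.
- Fallback: the C-O bond is formed on the terminal alkyne, where exo attack is also the Markovnikov mode, and the aryl group is delivered in the same operation. It sets out from 3 and 4, which are heated with Pd(OAc)2, PPh3, Et3N and n-Bu4NCl in DMF at 60 °C without copper. Anti oxypalladation by the arylpalladium iodide and reductive elimination should then give (E)-6-[(7-methoxy-2-oxochromen-8-yl)methylidene]oxan-2-one F2. Ring opening erases the alkene geometry, so the conditions of step 5 bring F2 back to the route at 7 and hence at 9.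

**Further compounds**
F0 | step 5 | none | none
F1 | step 7 | 8-(2-hydroxy-6-methoxyphenyl)-7-methoxychromen-2-one | COc1cccc(O)c1-c1c(OC)ccc2ccc(=O)oc12
F2 | step 4 | (E)-6-[(7-methoxy-2-oxochromen-8-yl)methylidene]oxan-2-one | O=C1CCC/C(=C\c2c(OC)ccc3ccc(=O)oc23)O1
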